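The flask gets half the substrate of the elm run against the same partner, and the question is what that change does to target.

| flask | substrate | partner | remark | time |
|---|---|---|---|---|
| elm | 0.40 M | 0.14 M | run made earlier |  |
| flask | 0.20 M | 0.140 M |  | 10 d |

elm run (percent of the substrate charged)

| time / d | target / % |
|---|---|
| 0.417 | 12.9 |
| 0.833 | 5.6 |
| 1.25 | 2.5 |
| 1.67 | 1.4 |
| 2.00 | 0.7 |
| 2.50 | 0.3 |
| 3.00 | 0.1 |

(standard deviation of a reading: 0.3 percentage points)

- percentages count the substrate that a species holds: one side product B counts as two
- the analysis behind the earlier runs scatters by 0.3 percentage points, standard deviation
- steps thought possible: loose pair -> side product A; substrate + target -> side product B; partner + loose pair -> isomer of the product; partner + tight pair -> target; tight pair <-> loose pair; target -> over-reaction product; substrate <-> tight pair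

- time, not beyond 10 d, at which the flask holds most target
- the amount of target, in percent of the substrate charged, at that time

In the elm run, target falls at a steady 1.97 d⁻¹, as read from 12.9 % at 0.417 d and 2.5 % at 1.25 d. A steady rate constant suggests that whatever attacks target stays nearly constant. Two of the steps thought possible take target: target alone to over-reaction product, and substrate + target to side product B. The readings don't separate them, so I wager on the second, with substrate frozen at a leftover level, which makes the loss pseudo-first-order.

Now I count in fractions of the substrate charged. One target takes one substrate and one partner, and one side product B takes one target and one more substrate. So if nothing else takes them, once both charges are used, the target left is two times the partner per substrate, less one; I call this the target balance 40.0 % for the flask. For the elm run the same sum gives −30.0 %, and a negative balance means target goes while that much substrate stays, which is the frozen level I assumed. Target also can't pass the partner charge, 70.0 % in the flask, so I expect the best between these two figures. The elm readings give me no time, since they fall from the first one on.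

The forecast says 22 % at 0.25 d, reasoning that “Halved substrate can only slow any bimolecular loss”. Its figure lies below my balance.

The flask holds 44.4 % of target at 0.650 d, above the balance and below the partner charge.

loose pair → side product A (k = 0.00280 min⁻¹); substrate + target → side product B (k = 0.00970 M⁻¹ min⁻¹); partner + loose pair → isomer of the product (k = 1.20 M⁻¹ min⁻¹); partner + tight pair → target (k = 3.50 M⁻¹ min⁻¹); tight pair ⇌ loose pair (K = 0.0990, k = 4.10 min⁻¹); target → over-reaction product (k = 3.20 × 10⁻⁷ min⁻¹); substrate ⇌ tight pair (K = 0.0700, k = 0.00210 min⁻¹) At that time 12.1 % of the charge is still substrate. The balance of 40.0 % stands against 37.8 % of target at 10.0 d. The neighbour flask with 0.34 M of substrate and the same partner has a balance of −17.6 %, and at 10.0 d it holds 0.00955 % of target beside 13.3 % of substrate.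

The readings were generated by integration for an exercise.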